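## Analysis of the target

The target is a diester of a fully substituted cyclopentane. The ring is numbered here so that C1 carries the CH2O–acyl arm, C2 a methyl group, C3 the second O–acyl group, C4 is the only methylene and C5 carries a 1,3-dihydroxypropan-2-yl group. The four ring stereocentres (1S, 2R, 3R, 5R in this numbering) are contiguous and alternate up and down, so every neighbouring pair (C5/C1, C1/C2, C2/C3) is trans and the C3 oxygen is cis to the C1 arm. Both acyl groups are the same (3S,4E)-4-formyl-3-(2-oxoethyl)hex-4-enoyl unit, whose single stereocentre carries a CH2CHO arm and the α-carbon of an (E)-2-ethylidene enal. The sensitive groups are four aldehydes (each chain is a 1,5-dialdehyde prone to hydration, cyclisation and aldol chemistry), two enals whose geometry must be kept, two esters (one on a hindered secondary alcohol) and a free 1,3-diol. The difficulty is that the six stereocentres fall into two sets that cannot influence each other, that the same chain must be placed on two different alcohols, and that four aldehydes must be released at the end without lactonisation. The strategy rests on one feature: in each chain C3 is β to the ester carbonyl C1 and is bonded to the trisubstituted alkenyl carbon C4, which is the pattern left by conjugate addition of an alkenyl metal to an (E)-enoate.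

## Retrosynthetic reasoning

**31 back to 28.** The four aldehydes of target 31 are kept masked until the last step: the two CH2CHO groups as diethyl acetals and the 1,3-diol as an acetonide (bis-enal 30). The enal carbonyls are carried one oxidation level lower, as allylic alcohols (29) protected as silyl ethers (28). No C–C bond is cut; the forward steps must free a primary allylic alcohol five atoms from an ester carbonyl without letting it lactonise, then oxidise it without touching the alkene geometry.

**28 to 19 and 27 (key disconnection).** In both chains the C3–C4 bond is cut. Cutting there removes both chain stereocentres and both ethylidene units at once, and leaves a bis[(E)-enoate] 19 with no chain stereocentre plus one alkenylboronic acid 27 of fixed geometry. The bond is β to an ester carbonyl, so a rhodium-catalysed asymmetric 1,4-addition can form it under control of a chiral ligand alone. That is what this target needs, since the ring stereocentres are too far away to help or interfere. The forward reaction must work twice on one molecule, with the same facial sense at both enoates and with retention of the alkene geometry of 27.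

**19 to 17 and 18, then 17 to 15 and 16.** Each enoate is cut at its C=C bond by cross-metathesis into an acrylate (bis-acrylate 17) and the terminal alkene 18, which brings the masked CH2CHO arm. The two ester C–O bonds of 17 are then cut to the core diol 15 and acryloyl chloride 16. This keeps the chain carbons in cheap achiral pieces and asks of the core only a double acylation.

**27 to 20.** The boronic acid 27 is traced to alkenyl bromide 24 by bromine–lithium exchange and borylation, both with retention. Bromide 24 comes from bromo alcohol 23 and bromo enal 22, and 22 from crotonaldehyde 20 by bromination and dehydrobromination. That elimination gives the Z bromide, which places the methyl cis to bromine and therefore cis to boron, so the E ethylidene of the target is fixed four steps before the key step.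

**15 to 12, 11 and 10.** The primary alcohol of 15 is traced to a vinyl group (ester 12), a hydroxymethyl equivalent that survives organometallic steps. The C3 oxygen is the one ring centre that substrate control sets the wrong way: a bulky hydride attacks ketone 10 anti to the neighbouring methyl and gives alcohol 11 with the oxygen cis to it. The C3–O bond is therefore formed with inversion (12 from 11), which uses the reliable kinetic selectivity instead of opposing it.

**10 to 6, 7 and 8.** The C1–vinyl and C2–methyl bonds are cut together. Enone 6 takes the vinyl group from 7 at its β-carbon anti to the C5 substituent, and the resulting enolate takes the methyl from 8 anti to the vinyl group. The single stereocentre of 6 thus sets C1 and C2, and the trans,trans arrangement is also the thermodynamic one at the epimerisable C2.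

**6 to 1 and 2.** Enone 6 is simplified by functional group changes to allylic alcohol 5, triol 4 and malonate 3. The bond from ring C5 to the malonate carbon is cut by an allylic alkylation of the single-enantiomer cyclopentenyl monoacetate 1 with dimethyl malonate 2. The absolute configuration of the whole ring is thereby bought with a catalogue compound.

## Alternatives that were turned down

**Alternative 1:** Each chain is treated as a 1,5-dialdehyde folded into a 2-alkoxy-3,4-dihydro-2H-pyran, cut at the bond from the chain stereocentre to the methylene of the future CH2CHO arm and at one ring C–O bond. The forward key step is an inverse-demand oxa-Diels–Alder reaction of a silyloxy-substituted enal (as 1-oxadiene) with a vinyl ether under a chiral chromium catalyst, giving the cis dihydropyran A1.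
- For: the stereocentre is made on a small fragment by a dependable catalytic cycloaddition, the two aldehydes emerge differentiated, and the valuable core only sees esterifications. On these points it is stronger than the chosen route, which runs a twofold catalytic reaction on the core.
- Against: A1 still lacks the ethylidene, which must be built on the enol ether carbon with E control. The silyloxyethyl arm must be oxidised to the acid, and an acid carrying an acid-labile mixed acetal must be coupled twice, once to hindered ring C3.
- Comparison: aldehyde differentiation is not needed here because all four are released together. The chosen route brings the complete ethylidene unit and the stereocentre in one step from a bromide of fixed geometry, in far fewer operations per chain.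

**Alternative 2:** The ring is cut between C1 and C5. An open-chain aldehyde carrying an alkylidene malonate is closed by enamine catalysis (a diarylprolinol silyl ether) in a 5-exo Michael addition to give A2, whose formyl and malonyl groups are the future CH2OH and CH(CH2OH)2.
- For: the ring closes with the C3 oxygen already in its final configuration, so no ketone reduction and inversion are needed. Here it is stronger than the chosen core synthesis.
- Against: the acyclic precursor needs its methyl and silyloxy stereocentres from separate asymmetric chemistry. Its alkylidene malonate has an acidic γ-methylene next to a silyloxy carbon, which invites deconjugation and elimination under the amine. Catalyst and substrate control may be mismatched, and nothing is done about the chain stereocentres or the four aldehydes.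
- Comparison: the chosen route takes its ring configuration from enantiopure 1 and substrate-controlled additions in a similar number of steps, and spends its one uncertain step on the chains, where two stereocentres and two alkenes are made at once.

**Alternative 3:** The ring is cut between the carbonyl carbon C3 and the methylene C4. A 4-pentenal with a 1,1-disubstituted alkene undergoes intramolecular hydroacylation on a cationic BINAP complex of monovalent rhodium (C–H insertion, hydride transfer to the internal alkene carbon, reductive elimination), giving cyclopentanone A3 and creating C5.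
- For: the ring closure is atom-economical and A3 already has the benzyloxymethyl arm at the right oxidation level. It is a close relative of ketone 10 and equal to it as a platform.
- Against: the pentenal has an epimerisable α-stereocentre next to a second one, decarbonylation competes, and the new C5 centre depends on a ligand–substrate match. The ketone still needs the same reduction and inversion as here, and the chains are untouched.
- Comparison: the chosen route reaches the equivalent ketone from 1 by four routine steps and one conjugate addition, so the hydroacylation would add risk in the core without removing any elsewhere.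

Key step: step 15

Remarks: ring positions C1–C5 in the text follow the numbering of the analysis; systematic names carry their own locants. Assumption: the facial sense of BINAP with (E)-enoates follows the established model (the (S)-ligand gives (R)-3-arylbutanoates from crotonates), so (R)-BINAP is specified for the (S) chain centres. Compound 1 is used as the commercial single enantiomer.

## Route

Step 1
Reactants: 1 (1R,4S)-4-hydroxycyclopent-2-en-1-yl acetate; 2 dimethyl malonate
Product: 3 dimethyl 2-[(1R,4S)-4-hydroxycyclopent-2-en-1-yl]propanedioate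
Conditions: NaH, Pd(PPh3)4 (3 mol %), THF, 0 °C → rt
Reagents that add atoms: dimethyl malonate 2, COC(=O)CC(=O)OC
Why: Tsuji–Trost allylic alkylation: zerovalent palladium ionises the allylic acetate with inversion and the soft malonate attacks anti to the metal at the allyl terminus remote from the carbinol, so the C–C bond forms with net retention (cis-1,4 product) and ring C5 of the target is set as R.

Step 2
Reactants: 3 dimethyl 2-[(1R,4S)-4-hydroxycyclopent-2-en-1-yl]propanedioate
Product: 4 2-[(1R,4S)-4-hydroxycyclopent-2-en-1-yl]propane-1,3-diol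
Conditions: LiAlH4, THF, 0 °C → rt; then Na2SO4·10H2O
Reagents that add atoms: none
Why: Hydride reduction of a malonic diester to the 2-substituted propane-1,3-diol; the isolated ring alkene and both stereocentres are not affected.

Step 3
Reactants: 4 2-[(1R,4S)-4-hydroxycyclopent-2-en-1-yl]propane-1,3-diol
Product: 5 (1S,4R)-4-(2,2-dimethyl-1,3-dioxan-5-yl)cyclopent-2-en-1-ol
Conditions: Me2C(OMe)2, PPTS (cat.), CH2Cl2, rt; then MeOH (brief)
Reagents that add atoms: 2,2-dimethoxypropane, COC(C)(C)OC
Why: Acid-catalysed transketalisation; the primary 1,3-diol closes the six-membered 1,3-dioxane much more readily than any ring through the secondary hydroxyl, and the short methanol treatment removes any mixed ketal from the allylic oxygen.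

Step 4
Reactants: 5 (1S,4R)-4-(2,2-dimethyl-1,3-dioxan-5-yl)cyclopent-2-en-1-ol
Product: 6 (4R)-4-(2,2-dimethyl-1,3-dioxan-5-yl)cyclopent-2-en-1-one
Conditions: MnO2, CH2Cl2, rt
Reagents that add atoms: none
Why: Neutral allylic oxidation on MnO2 gives the enone without enolising the γ-stereocentre (ring C5) and without touching the ketal.

Step 5
Reactants: 6 (4R)-4-(2,2-dimethyl-1,3-dioxan-5-yl)cyclopent-2-en-1-one; 7 vinylmagnesium bromide; 8 iodomethane
Product: 10 (2R,3S,4R)-4-(2,2-dimethyl-1,3-dioxan-5-yl)-3-ethenyl-2-methylcyclopentan-1-one, via enol silane 9 (not isolated)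
Conditions: CH2=CHMgBr, CuBr·SMe2 (10 mol %), TMSCl, THF, −78 °C; then MeLi, THF, 0 °C; MeI, DMPU, −78 → −20 °C
Reagents that add atoms: vinylmagnesium bromide 7, C=C[Mg]Br; iodomethane 8, CI
Why: Copper-catalysed, TMSCl-accelerated conjugate addition puts the vinyl group (a masked hydroxymethyl) on ring C1 anti to the C5 substituent; MeLi cleaves the enol silane to the regiodefined lithium enolate, which is methylated anti to the vinyl group, so C5/C1/C2 come out all-trans, which is also the thermodynamic arrangement at the epimerisable C2.

Step 6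
Reactants: 10 (2R,3S,4R)-4-(2,2-dimethyl-1,3-dioxan-5-yl)-3-ethenyl-2-methylcyclopentan-1-one
Product: 11 (1S,2R,3S,4R)-4-(2,2-dimethyl-1,3-dioxan-5-yl)-3-ethenyl-2-methylcyclopentan-1-ol
Conditions: LiBH(s-Bu)3 (L-Selectride), THF, −78 °C; then aq. NaOH, H2O2
Reagents that add atoms: none
Why: The bulky trialkylborohydride attacks the cyclopentanone from the face opposite to the adjacent methyl group (and opposite to the C5 substituent), which should give cleanly the alcohol cis to the methyl, the C3 epimer of what the target needs.

Step 7
Reactants: 11 (1S,2R,3S,4R)-4-(2,2-dimethyl-1,3-dioxan-5-yl)-3-ethenyl-2-methylcyclopentan-1-ol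
Product: 12 (1R,2R,3S,4R)-4-(2,2-dimethyl-1,3-dioxan-5-yl)-3-ethenyl-2-methylcyclopentyl 4-nitrobenzoate
Conditions: 4-O2NC6H4CO2H, PPh3, DIAD, THF, 0 °C → rt
Reagents that add atoms: 4-nitrobenzoic acid, OC(=O)c1ccc(cc1)[N+](=O)[O-]
Why: Mitsunobu reaction with an acidic carboxylic acid; SN2 displacement of the oxyphosphonium inverts ring C3 and places the oxygen trans to the methyl and cis to the C1 arm, as in the target.

Step 8
Reactants: 12 (1R,2R,3S,4R)-4-(2,2-dimethyl-1,3-dioxan-5-yl)-3-ethenyl-2-methylcyclopentyl 4-nitrobenzoate
Product: 15 (1R,2R,3S,4R)-4-(2,2-dimethyl-1,3-dioxan-5-yl)-3-(hydroxymethyl)-2-methylcyclopentan-1-ol, via formyl ester 13 (not isolated), via hydroxymethyl ester 14 (not isolated)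
Conditions: O3, CH2Cl2/MeOH, −78 °C; NaBH4, −78 → 0 °C; then K2CO3, MeOH, rt
Reagents that add atoms: ozone, O=[O+][O-]
Why: Ozonolysis of the terminal alkene, borohydride reduction of the aldehyde and base-catalysed methanolysis of the activated aryl ester in one pot; the aldehyde exists only at low temperature and its α-centre (ring C1) already sits in the favoured trans,trans arrangement.

Step 9
Reactants: 15 (1R,2R,3S,4R)-4-(2,2-dimethyl-1,3-dioxan-5-yl)-3-(hydroxymethyl)-2-methylcyclopentan-1-ol; 16 acryloyl chloride
Product: 17 (1R,2R,3S,4R)-4-(2,2-dimethyl-1,3-dioxan-5-yl)-2-methyl-3-[(prop-2-enoyloxy)methyl]cyclopentyl prop-2-enoate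
Conditions: CH2=CHCOCl, Et3N, DMAP (cat.), CH2Cl2, −20 → 0 °C
Reagents that add atoms: acryloyl chloride 16, C=CC(=O)Cl
Why: DMAP-catalysed acylation of the primary and the secondary hydroxyl with the acid chloride; no stereocentre is involved and the ketal is stable to the basic medium.

Step 10
Reactants: 17 (1R,2R,3S,4R)-4-(2,2-dimethyl-1,3-dioxan-5-yl)-2-methyl-3-[(prop-2-enoyloxy)methyl]cyclopentyl prop-2-enoate; 18 4,4-diethoxybut-1-ene
Product: 19 (1R,2R,3S,4R)-3-({[(2E)-5,5-diethoxypent-2-enoyl]oxy}methyl)-4-(2,2-dimethyl-1,3-dioxan-5-yl)-2-methylcyclopentyl (2E)-5,5-diethoxypent-2-enoate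
Conditions: second-generation Grubbs catalyst (5 mol %), 18 (6 equiv), CH2Cl2, 40 °C
Reagents that add atoms: 4,4-diethoxybut-1-ene 18, C=CCC(OCC)OCC
Why: Olefin cross-metathesis between the electron-poor acrylates, which do not homodimerise, and an excess of the electron-rich terminal alkene; the disubstituted enoates form as the E isomers under thermodynamic control.

Step 11
Reactants: 20 (E)-but-2-enal
Product: 22 (Z)-2-bromobut-2-enal, via 2,3-dibromobutanal 21 (not isolated)
Conditions: Br2, CH2Cl2, 0 °C; then Et3N, 0 °C → rt
Reagents that add atoms: bromine, BrBr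
Why: Bromine adds across the alkene and the amine removes the acidic α-hydrogen with loss of the β-bromide; the 2-bromo enal forms as the more stable Z isomer, with methyl trans to formyl and cis to bromine.

Step 12
Reactants: 22 (Z)-2-bromobut-2-enal
Product: 23 (Z)-2-bromobut-2-en-1-ol
Conditions: NaBH4, CeCl3·7H2O, MeOH, 0 °C
Reagents that add atoms: none
Why: Luche 1,2-reduction of the enal; the alkene and its geometry are not touched.

Step 13
Reactants: 23 (Z)-2-bromobut-2-en-1-ol
Product: 24 {[(2Z)-2-bromobut-2-en-1-yl]oxy}(tert-butyl)dimethylsilane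
Conditions: TBSCl, imidazole, CH2Cl2, rt
Reagents that add atoms: tert-butyldimethylsilyl chloride, CC(C)(C)[Si](C)(C)Cl
Why: Standard silylation of a primary allylic alcohol; the bulky silyl ether is a poor leaving group and a poor ligand, which matters for the alkenylrhodium of step 15.

Step 14
Reactants: 24 {[(2Z)-2-bromobut-2-en-1-yl]oxy}(tert-butyl)dimethylsilane
Product: 27 [(2E)-1-{[tert-butyl(dimethyl)silyl]oxy}but-2-en-2-yl]boronic acid, via alkenyllithium 25 (not isolated), via lithium alkenylborate 26 (not isolated)
Conditions: t-BuLi (2.1 equiv), Et2O, −78 °C; B(OiPr)3, −78 °C → rt; then 1 M HCl to pH 5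
Reagents that add atoms: triisopropyl borate, CC(C)OB(OC(C)C)OC(C)C; water, O
Why: Bromine–lithium exchange on an alkenyl bromide and trapping with a trialkyl borate both proceed with retention at low temperature, so boron ends cis to the methyl group; the descriptor changes from Z to E only because carbon outranks boron.

Step 15
Reactants: 19 (1R,2R,3S,4R)-3-({[(2E)-5,5-diethoxypent-2-enoyl]oxy}methyl)-4-(2,2-dimethyl-1,3-dioxan-5-yl)-2-methylcyclopentyl (2E)-5,5-diethoxypent-2-enoate; 27 [(2E)-1-{[tert-butyl(dimethyl)silyl]oxy}but-2-en-2-yl]boronic acid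
Product: 28 (1R,2R,3S,4R)-3-({[(3S)-3-[(2E)-1-{[tert-butyl(dimethyl)silyl]oxy}but-2-en-2-yl]-5,5-diethoxypentanoyl]oxy}methyl)-4-(2,2-dimethyl-1,3-dioxan-5-yl)-2-methylcyclopentyl (3S)-3-[(2E)-1-{[tert-butyl(dimethyl)silyl]oxy}but-2-en-2-yl]-5,5-diethoxypentanoate
Conditions: Rh(acac)(C2H4)2 (10 mol %), (R)-BINAP (11 mol %), Et3N, dioxane/H2O (10:1), 100 °C; 27 (6 equiv) in three portions
Reagents that add atoms: boronic acid 27, C/C=C(/CO[Si](C)(C)C(C)(C)C)B(O)O
Why: This is the rhodium-catalysed asymmetric 1,4-addition of an alkenylboronic acid to α,β-unsaturated esters (Hayashi–Miyaura reaction), run on both enoates of 19. Water and the boronic acid turn the acac precatalyst into a hydroxo complex of monovalent rhodium carrying (R)-BINAP, and transmetalation from boron gives the alkenylrhodium with retention of alkene geometry. The (E)-enoate then inserts into the Rh–C bond so that the alkenyl carbon goes to the β-carbon, and water protonates the oxa-π-allylrhodium and returns Rh–OH. No ring is closed. Each new stereocentre (C3 of each chain) is controlled by the ligand alone: the (S)-ligand delivers carbon to the α-si face of (E)-enoates, so (R)-BINAP attacks the α-re face, which with the priority order alkenyl > CH2CO2R > CH2CH(OEt)2 is S; the ring stereocentres are too remote to interfere, so one ligand serves both enoates. The E ethylidene is secured because boron is cis to the methyl in 27 and neither transmetalation nor insertion changes that. The step also needs 1,4-addition without loss of the acetals, the ketal or the silyl ethers, which the near-neutral medium secures, with Et3N buffering the boronic acid. The excess of 27 added in portions offsets protodeboronation.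

Step 16
Reactants: 28 (the bis-silyl ether from step 15)
Product: 29 (1R,2R,3S,4R)-3-({[(3S)-5,5-diethoxy-3-[(2E)-1-hydroxybut-2-en-2-yl]pentanoyl]oxy}methyl)-4-(2,2-dimethyl-1,3-dioxan-5-yl)-2-methylcyclopentyl (3S)-5,5-diethoxy-3-[(2E)-1-hydroxybut-2-en-2-yl]pentanoate
Conditions: HF·pyridine, pyridine, THF, 0 °C → rt
Reagents that add atoms: none
Why: Fluoride cleavage of the two primary allylic silyl ethers under buffered, non-basic and anhydrous conditions, chosen so that no alkoxide forms that could attack the ester carbonyl five atoms away and so that the acetals and the ketal stay intact.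

Step 17
Reactants: 29 (the bis-allylic alcohol from step 16)
Product: 30 (1R,2R,3S,4R)-3-({[(3S,4E)-3-(2,2-diethoxyethyl)-4-formylhex-4-enoyl]oxy}methyl)-4-(2,2-dimethyl-1,3-dioxan-5-yl)-2-methylcyclopentyl (3S,4E)-3-(2,2-diethoxyethyl)-4-formylhex-4-enoate
Conditions: MnO2, CH2Cl2, rt (directly on crude 29)
Reagents that add atoms: none
Why: MnO2 oxidises allylic alcohols selectively to enals under neutral conditions; the E geometry (methyl trans to formyl) is kept and is also the more stable one.

Step 18
Reactants: 30 (the bis-enal from step 17)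
Product: 31 (1R,2R,3S,4R)-4-(1,3-dihydroxypropan-2-yl)-3-({[(3S,4E)-4-formyl-3-(2-oxoethyl)hex-4-enoyl]oxy}methyl)-2-methylcyclopentyl (3S,4E)-4-formyl-3-(2-oxoethyl)hex-4-enoate (target, CNP0313563.1)
Conditions: 1 M HCl, THF, 0 °C → rt
Reagents that add atoms: water, O
Why: Aqueous acid hydrolysis of the two diethyl acetals and the acetonide; no stereocentre is α to a carbonyl, the esters are stable to dilute acid at room temperature, and the enal geometry is the thermodynamic one.

## Compound list

1 | (1R,4S)-4-hydroxycyclopent-2-en-1-yl acetate (cis) | C1=C[C@@H](O)C[C@H]1OC(C)=O | starting material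
2 | dimethyl malonate | COC(=O)CC(=O)OC | starting material
3 | dimethyl 2-[(1R,4S)-4-hydroxycyclopent-2-en-1-yl]propanedioate | C1=C[C@@H](O)C[C@H]1C(C(=O)OC)C(=O)OC | intermediate
4 | 2-[(1R,4S)-4-hydroxycyclopent-2-en-1-yl]propane-1,3-diol | C1=C[C@@H](O)C[C@H]1C(CO)CO | intermediate
5 | (1S,4R)-4-(2,2-dimethyl-1,3-dioxan-5-yl)cyclopent-2-en-1-ol | C1=C[C@@H](O)C[C@H]1C2COC(C)(C)OC2 | intermediate
6 | (4R)-4-(2,2-dimethyl-1,3-dioxan-5-yl)cyclopent-2-en-1-one | C1=CC(=O)C[C@H]1C2COC(C)(C)OC2 | intermediate
7 | vinylmagnesium bromide | C=C[Mg]Br | starting material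
8 | iodomethane | CI | starting material
9 | {[(3S,4R)-4-(2,2-dimethyl-1,3-dioxan-5-yl)-3-ethenylcyclopent-1-en-1-yl]oxy}trimethylsilane | C=C[C@@H]1C=C(O[Si](C)(C)C)C[C@H]1C2COC(C)(C)OC2 | intermediate
10 | (2R,3S,4R)-4-(2,2-dimethyl-1,3-dioxan-5-yl)-3-ethenyl-2-methylcyclopentan-1-one | C=C[C@@H]1[C@@H](C)C(=O)C[C@H]1C2COC(C)(C)OC2 | intermediate
11 | (1S,2R,3S,4R)-4-(2,2-dimethyl-1,3-dioxan-5-yl)-3-ethenyl-2-methylcyclopentan-1-ol | C=C[C@@H]1[C@@H](C)[C@@H](O)C[C@H]1C2COC(C)(C)OC2 | intermediate
12 | (1R,2R,3S,4R)-4-(2,2-dimethyl-1,3-dioxan-5-yl)-3-ethenyl-2-methylcyclopentyl 4-nitrobenzoate | C=C[C@@H]1[C@@H](C)[C@H](OC(=O)c3ccc(cc3)[N+](=O)[O-])C[C@H]1C2COC(C)(C)OC2 | intermediate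
13 | (1R,2R,3S,4S)-4-(2,2-dimethyl-1,3-dioxan-5-yl)-3-formyl-2-methylcyclopentyl 4-nitrobenzoate | O=C[C@@H]1[C@@H](C)[C@H](OC(=O)c3ccc(cc3)[N+](=O)[O-])C[C@H]1C2COC(C)(C)OC2 | intermediate
14 | (1R,2R,3S,4R)-4-(2,2-dimethyl-1,3-dioxan-5-yl)-3-(hydroxymethyl)-2-methylcyclopentyl 4-nitrobenzoate | OC[C@@H]1[C@@H](C)[C@H](OC(=O)c3ccc(cc3)[N+](=O)[O-])C[C@H]1C2COC(C)(C)OC2 | intermediate
15 | (1R,2R,3S,4R)-4-(2,2-dimethyl-1,3-dioxan-5-yl)-3-(hydroxymethyl)-2-methylcyclopentan-1-ol | OC[C@@H]1[C@@H](C)[C@H](O)C[C@H]1C2COC(C)(C)OC2 | intermediate
16 | acryloyl chloride | C=CC(=O)Cl | starting material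
17 | (1R,2R,3S,4R)-4-(2,2-dimethyl-1,3-dioxan-5-yl)-2-methyl-3-[(prop-2-enoyloxy)methyl]cyclopentyl prop-2-enoate | C=CC(=O)OC[C@@H]1[C@@H](C)[C@H](OC(=O)C=C)C[C@H]1C2COC(C)(C)OC2 | intermediate
18 | 4,4-diethoxybut-1-ene (3-butenal diethyl acetal) | C=CCC(OCC)OCC | starting material
19 | (1R,2R,3S,4R)-3-({[(2E)-5,5-diethoxypent-2-enoyl]oxy}methyl)-4-(2,2-dimethyl-1,3-dioxan-5-yl)-2-methylcyclopentyl (2E)-5,5-diethoxypent-2-enoate | CCOC(OCC)C/C=C/C(=O)OC[C@@H]1[C@@H](C)[C@H](OC(=O)/C=C/CC(OCC)OCC)C[C@H]1C2COC(C)(C)OC2 | intermediate
20 | (E)-but-2-enal (crotonaldehyde) | C/C=C/C=O | starting material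
21 | 2,3-dibromobutanal (racemic) | CC(Br)C(Br)C=O | intermediate
22 | (Z)-2-bromobut-2-enal | C/C=C(\Br)C=O | intermediate
23 | (Z)-2-bromobut-2-en-1-ol | C/C=C(\Br)CO | intermediate
24 | {[(2Z)-2-bromobut-2-en-1-yl]oxy}(tert-butyl)dimethylsilane | C/C=C(\Br)CO[Si](C)(C)C(C)(C)C | intermediate
25 | [(2E)-1-{[tert-butyl(dimethyl)silyl]oxy}but-2-en-2-yl]lithium | C/C=C(\[Li])CO[Si](C)(C)C(C)(C)C | intermediate
26 | lithium [(2E)-1-{[tert-butyl(dimethyl)silyl]oxy}but-2-en-2-yl]tri(propan-2-yloxy)borate | [Li+].C/C=C(\[B-](OC(C)C)(OC(C)C)OC(C)C)CO[Si](C)(C)C(C)(C)C | intermediate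
27 | [(2E)-1-{[tert-butyl(dimethyl)silyl]oxy}but-2-en-2-yl]boronic acid | C/C=C(/CO[Si](C)(C)C(C)(C)C)B(O)O | intermediate
28 | (1R,2R,3S,4R)-3-({[(3S)-3-[(2E)-1-{[tert-butyl(dimethyl)silyl]oxy}but-2-en-2-yl]-5,5-diethoxypentanoyl]oxy}methyl)-4-(2,2-dimethyl-1,3-dioxan-5-yl)-2-methylcyclopentyl (3S)-3-[(2E)-1-{[tert-butyl(dimethyl)silyl]oxy}but-2-en-2-yl]-5,5-diethoxypentanoate | C/C=C(/CO[Si](C)(C)C(C)(C)C)[C@@H](CC(OCC)OCC)CC(=O)OC[C@@H]1[C@@H](C)[C@H](OC(=O)C[C@H](CC(OCC)OCC)/C(CO[Si](C)(C)C(C)(C)C)=C\C)C[C@H]1C2COC(C)(C)OC2 | intermediate
29 | (1R,2R,3S,4R)-3-({[(3S)-5,5-diethoxy-3-[(2E)-1-hydroxybut-2-en-2-yl]pentanoyl]oxy}methyl)-4-(2,2-dimethyl-1,3-dioxan-5-yl)-2-methylcyclopentyl (3S)-5,5-diethoxy-3-[(2E)-1-hydroxybut-2-en-2-yl]pentanoate | C/C=C(/CO)[C@@H](CC(OCC)OCC)CC(=O)OC[C@@H]1[C@@H](C)[C@H](OC(=O)C[C@H](CC(OCC)OCC)/C(CO)=C\C)C[C@H]1C2COC(C)(C)OC2 | intermediate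
30 | (1R,2R,3S,4R)-3-({[(3S,4E)-3-(2,2-diethoxyethyl)-4-formylhex-4-enoyl]oxy}methyl)-4-(2,2-dimethyl-1,3-dioxan-5-yl)-2-methylcyclopentyl (3S,4E)-3-(2,2-diethoxyethyl)-4-formylhex-4-enoate | C/C=C(/C=O)[C@@H](CC(OCC)OCC)CC(=O)OC[C@@H]1[C@@H](C)[C@H](OC(=O)C[C@H](CC(OCC)OCC)/C(C=O)=C\C)C[C@H]1C2COC(C)(C)OC2 | intermediate
31 | (1R,2R,3S,4R)-4-(1,3-dihydroxypropan-2-yl)-3-({[(3S,4E)-4-formyl-3-(2-oxoethyl)hex-4-enoyl]oxy}methyl)-2-methylcyclopentyl (3S,4E)-4-formyl-3-(2-oxoethyl)hex-4-enoate | C/C=C(/C=O)[C@@H](CC=O)CC(=O)OC[C@@H]1[C@@H](C)[C@H](OC(=O)C[C@H](CC=O)/C(C=O)=C\C)C[C@H]1C(CO)CO | target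

## Step count and least certain steps

Total: 18 steps. Longest linear sequence: 14 steps (steps 1–10 and 15–18 from 1); the boronic acid branch is 4 steps (11–14).

**Step 15 (key step).** Three processes threaten it.
- The alkenylrhodium carries an allylic oxygen β to the metal. β-Oxygen elimination to an allene, together with protodeboronation, can use up the reagent before the second enoate has reacted and leave the mono-adduct.
- Acetal hydrolysis at 100 °C would expose aldehydes to 1,2-addition.
- Imperfect facial selectivity at either enoate gives diastereomers that differ only at remote centres and will be hard to separate.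
- Fallback: move the addition off the core. It sets out from 15 (with 18 and 27) and returns at 28. Methyl acrylate and 18 are cross-metathesised to methyl (2E)-5,5-diethoxypent-2-enoate F1. The same rhodium/(R)-BINAP addition of 27 to this simple monoester, where a large excess of reagent and an enantiomeric upgrade are affordable, gives methyl (3S)-3-[(2E)-1-{[tert-butyl(dimethyl)silyl]oxy}but-2-en-2-yl]-5,5-diethoxypentanoate F2. LiOH in THF/H2O gives (3S)-3-[(2E)-1-{[tert-butyl(dimethyl)silyl]oxy}but-2-en-2-yl]-5,5-diethoxypentanoic acid F3, and double esterification of 15 with F3 (EDC·HCl, DMAP) gives 28.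

**Step 5.** Proton transfer between the product ketone and the enolate during methylation can lead to over-methylation or methylation on the C4 side, and a slow alkylation erodes the trans selectivity.
- Fallback: install the methyl before the conjugate addition. It sets out from 6 and returns at 10. α-Iodination (I2, pyridine) gives (4S)-4-(2,2-dimethyl-1,3-dioxan-5-yl)-2-iodocyclopent-2-en-1-one F4. Stille methylation (Me4Sn, Pd2(dba)3, AsPh3, CuI) gives (4R)-4-(2,2-dimethyl-1,3-dioxan-5-yl)-2-methylcyclopent-2-en-1-one F5. The copper-catalysed addition of 7, followed by protonation and base equilibration of the α-methyl centre, gives 10.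

**Step 7.** The oxyphosphonium on a secondary cyclopentyl carbon flanked by a methine can eliminate to the cyclopentene instead of being displaced, because the incoming carboxylate must approach past the C1 substituent.
- Fallback: a thermodynamically controlled reduction instead of reduction and inversion. It sets out from 10 and returns at 15. Dissolving-metal reduction (Li, liquid NH3/THF, EtOH, −78 °C) favours the more stable alcohol trans to the methyl, (1R,2R,3S,4R)-4-(2,2-dimethyl-1,3-dioxan-5-yl)-3-ethenyl-2-methylcyclopentan-1-ol F6, which is separated from its epimer 11. Ozonolysis with NaBH4 work-up gives 15 directly.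

**Step 14.** The alkenyllithium 25 has a silyloxy group on the adjacent carbon. Silyl migration from oxygen to carbon on warming, or protodeboronation of 27 during acidic work-up, would lower the supply of reagent for a step that needs a large excess.
- Fallback: a borylation that avoids the organolithium. It sets out from 24 and returns at 27. Miyaura borylation (B2pin2, PdCl2(PPh3)2, PPh3, KOPh, toluene, 50 °C) gives tert-butyl(dimethyl){[(2E)-2-(4,4,5,5-tetramethyl-1,3,2-dioxaborolan-2-yl)but-2-en-1-yl]oxy}silane F7. Oxidative removal of pinacol (NaIO4, NH4OAc, acetone/H2O) gives 27.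

**Step 16.** Each freed hydroxyl is δ to an ester carbonyl and is held close to it by the shared sp2 carbon. Six-membered lactonisation would expel the core alcohol and destroy the diester.
- Fallback: carry the enal carbon as an acetal so that no free alcohol ever forms. It sets out from 22 and 19 and returns at 31. Acetalisation of 22 (HC(OEt)3, EtOH, cat. TsOH) gives (Z)-2-bromo-1,1-diethoxybut-2-ene F8. Lithiation and borylation as in step 14, with neutral work-up, give [(2E)-1,1-diethoxybut-2-en-2-yl]boronic acid F9. Its addition to 19 under the conditions of step 15 gives the tetra-acetal F10 (the analogue of 28 with CH(OEt)2 in place of each CH2OSi group), and the hydrolysis of step 18 then gives 31 in one operation.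

## Further compounds

F1 | step 15 | methyl (2E)-5,5-diethoxypent-2-enoate | CCOC(OCC)C/C=C/C(=O)OC
F2 | step 15 | methyl (3S)-3-[(2E)-1-{[tert-butyl(dimethyl)silyl]oxy}but-2-en-2-yl]-5,5-diethoxypentanoate | C/C=C(/CO[Si](C)(C)C(C)(C)C)[C@@H](CC(OCC)OCC)CC(=O)OC
F3 | step 15 | (3S)-3-[(2E)-1-{[tert-butyl(dimethyl)silyl]oxy}but-2-en-2-yl]-5,5-diethoxypentanoic acid | C/C=C(/CO[Si](C)(C)C(C)(C)C)[C@@H](CC(OCC)OCC)CC(=O)O
F4 | step 5 | (4S)-4-(2,2-dimethyl-1,3-dioxan-5-yl)-2-iodocyclopent-2-en-1-one | C1=C(I)C(=O)C[C@H]1C2COC(C)(C)OC2
F5 | step 5 | (4R)-4-(2,2-dimethyl-1,3-dioxan-5-yl)-2-methylcyclopent-2-en-1-one | C1=C(C)C(=O)C[C@H]1C2COC(C)(C)OC2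
F6 | step 7 | (1R,2R,3S,4R)-4-(2,2-dimethyl-1,3-dioxan-5-yl)-3-ethenyl-2-methylcyclopentan-1-ol | C=C[C@@H]1[C@@H](C)[C@H](O)C[C@H]1C2COC(C)(C)OC2
F7 | step 14 | tert-butyl(dimethyl){[(2E)-2-(4,4,5,5-tetramethyl-1,3,2-dioxaborolan-2-yl)but-2-en-1-yl]oxy}silane | C/C=C(/CO[Si](C)(C)C(C)(C)C)B1OC(C)(C)C(C)(C)O1
F8 | step 16 | (Z)-2-bromo-1,1-diethoxybut-2-ene | C/C=C(\Br)C(OCC)OCC
F9 | step 16 | [(2E)-1,1-diethoxybut-2-en-2-yl]boronic acid | C/C=C(/C(OCC)OCC)B(O)O
F10 | step 16 | (1R,2R,3S,4R)-3-({[(3S)-3-[(2E)-1,1-diethoxybut-2-en-2-yl]-5,5-diethoxypentanoyl]oxy}methyl)-4-(2,2-dimethyl-1,3-dioxan-5-yl)-2-methylcyclopentyl (3S)-3-[(2E)-1,1-diethoxybut-2-en-2-yl]-5,5-diethoxypentanoate | C/C=C(/C(OCC)OCC)[C@@H](CC(OCC)OCC)CC(=O)OC[C@@H]1[C@@H](C)[C@H](OC(=O)C[C@H](CC(OCC)OCC)/C(C(OCC)OCC)=C\C)C[C@H]1C2COC(C)(C)OC2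
A1 | alternative 1 | (2R,4R)-4-[2-(tert-butyldimethylsilyloxy)ethyl]-2-ethoxy-3,4-dihydro-2H-pyran (cis) | CC(C)(C)[Si](C)(C)OCC[C@@H]1C[C@H](OCC)OC=C1
A2 | alternative 2 | dimethyl 2-[(1R,2S,3R,4R)-2-formyl-3-methyl-4-(tert-butyldimethylsilyloxy)cyclopentyl]propanedioate | O=C[C@@H]1[C@@H](C)[C@H](O[Si](C)(C)C(C)(C)C)C[C@H]1C(C(=O)OC)C(=O)OC
A3 | alternative 3 | (2R,3S,4R)-3-[(benzyloxy)methyl]-4-(2,2-dimethyl-1,3-dioxan-5-yl)-2-methylcyclopentan-1-one | O(Cc3ccccc3)C[C@@H]1[C@@H](C)C(=O)C[C@H]1C2COC(C)(C)OC2
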